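## The problem

The target 17 is a biflavonoid. A (2S)-flavanone (benzo ring A, dihydropyranone ring C, 4-hydroxyphenyl ring B) and a flavone (phenylene ring D, pyranone ring E, dihydroxybenzo ring F) share one oxygen, which links C6 of ring A to the para carbon of ring D. That oxygen sits between the C5 hydroxyl and the C7 methoxyl of ring A, so the diaryl ether is doubly ortho-substituted on an electron-rich ring and is best made early, on small pieces, with an activated aryl halide. The only stereocentre is C2 of ring C; nothing else in the molecule can control it, so a chiral catalyst must. It is also the most fragile point, because base opens ring C by β-elimination of O1 to the 2'-hydroxychalcone and returns racemic material; C2 should therefore be set late and see no base afterwards. Ring A carries three different oxygens in a row (OH, OAr, OMe), yet it can come from a symmetric 2,6-dimethoxyhydroquinone, because the C4 carbonyl later activates only the peri methyl ether for cleavage. Four phenols are free in the target, and the hydroquinone-type intermediates on the way oxidise in air under base. The key step rests on ring E (O1, C2, C3, C4, C4a, C8a): it is bonded to ring D through carbon at C2, and C4 is a single carbon between C4a and the C3–C2 unit, so the ring divides into an ortho-iodophenol, carbon monoxide and an arylacetylene.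

## Retrosynthesis

**17 from 16.** The last operation cuts no skeletal bond: three benzyl ethers and the C5 methyl ether of tribenzyl dimethyl ether 16 are cleaved by one Lewis acid. Benzyl is chosen for the flavone and ring B oxygens because it survives amine, heat, acid and palladium and leaves under the conditions that also cleave the chelated methyl ether. The forward step must leave the C7 methyl ether, the diaryl ether and C2 untouched.

**16 from 14 and 15.** The C2–aryl bond of ring C is cut, giving chromone 14 and 4-(benzyloxy)phenylboronic acid 15. The neighbouring cut, O1–C2 by cyclisation of a chalcone, gives racemic flavanone under the basic conditions that also racemise it. The conjugate arylation sets C2 under neutral conditions with a chiral palladium catalyst. The precursor 14 is achiral, and its second enone (ring E) is 2-aryl-substituted and should not compete.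

**14 from 12.** O1–C2 and C2–C3 of ring C are cut, removing one carbon and leaving ortho-hydroxyacetophenone 12. The forward reaction is the enaminone route to chromones with a formamide acetal. It needs only that the flavone and the benzyl ethers tolerate mild heat and dilute acid.

**12 from 8, 9 and 6 (key step).** Ring E is cut at C4a–C4, C4–C3 and O1–C2, giving 3,5-bis(benzyloxy)-2-iodophenol 8, carbon monoxide 9 and arylacetylene 6. The alternative of joining the halves at the ether oxygen late would require substitution at a hindered phenoxide on a large, base-sensitive molecule. Here the halves are joined through carbon, and the ether is already in 6. The acetyl group and its chelated hydroxyl ride through as spectators, so no protecting group is removed after the coupling and no Lewis-acid acylation is run in the presence of the benzyl ethers.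

**6 from 5.** The alkyne is traced to aldehyde 5 by a one-carbon homologation with a diazophosphonate. The aldehyde is the activating group of the preceding substitution, so it serves twice.

**5 from 3 and 4.** The diaryl ether C–O bond on ring D is cut, giving dihydroxyketone 3 and 4-fluorobenzaldehyde 4. Placing the acetyl group before the arylation is the central choice of the front end. The hydroxyl next to the ketone is masked by chelation, so the hindered hydroxyl between the methoxyl groups is the one arylated. A silyl ether on the unhindered oxygen was considered and rejected, because the substitution releases fluoride, which would cleave it and scramble the site of arylation.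

**3 from 2 from 1.** The C-acetyl bond is cut back to 2,6-dimethoxyhydroquinone 2, which comes from commercial quinone 1 by reduction. The two free ring positions of 2 are equivalent and both ortho to the unhindered hydroxyl, so the acetylation has no regiochemical question.

**8 from 7.** The C–I bond is cut back to commercial 3,5-bis(benzyloxy)phenol 7. The forward iodination must go ortho to hydroxyl and not between the two benzyloxy groups.

## Roads not taken

**Alternative 1:** The cut runs through ring D itself, at two of its C–C bonds. In the forward direction aryl ethynyl ether A2 adds across C3 and C6 of methyl coumalate A3, and loss of CO2 gives para-aryloxybenzoate A1.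
- Merits: the ether oxygen is attached to an sp carbon before the ring exists, so no hindered phenoxide attacks an arene. The polarity of the partners places the aryloxy group para to the ester. No fluoride is released, so a silyl ether on the other oxygen would survive.
- Weak points: the ring built is an unadorned para-phenylene, which 4 already supplies. A2 must be made from the hindered phenol through a dichlorovinyl ether and strong base, and is heat-sensitive, while the cycloaddition needs heat. A1 is only an ester, so ring E, ring C and C2 are all still to be made.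
- Comparison: this road is better in one respect, because it does not depend on the substitution of step 3; were that to fail, it is the way around. The chosen plan sets against it a one-operation ether synthesis from 3 and 4 and about three fewer steps to the alkyne.

**Alternative 2:** The cut is at C8–C8a and C4a–C5, so ring A is made last. Diene A6 adds through its CH2 terminus to C8a of enantiopure bromodihydropyranone A5, the C4a enolate closes on the ester carbon, and loss of HBr gives A4.
- Merits: it is the most convergent road. C5 arrives as a free hydroxyl and C7 as a methyl ether, so no selective demethylation is needed and only debenzylation separates A4 from 17. The stereocentre of A5 can come from a reliable asymmetric hetero-Diels–Alder reaction on a small aldehyde.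
- Weak points: after the conjugate addition the C4a enolate has O1 on its β-carbon C8a, and expulsion of O1 opens ring C irreversibly. The base needed to lose HBr also threatens the flavanone that is formed. A6 is a large, fully oxygenated silyl ketene acetal that must carry the whole flavone, and annulations of 2-aryloxy dienes of this kind with α-bromoenones have little precedent.
- Comparison: in the end game this road is better than the chosen one, since it avoids the Lewis-acid demethylation of step 9. The chosen plan sets against it reactions of well-known classes and a stereocentre formed under neutral conditions after all enolate chemistry is over.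

**Alternative 3:** The cut is at O1–C8a and C4–C4a. Fluoride releases the C4a≡C8a aryne from silylaryl triflate A9; the alkoxide of (S)-hydroxy ester A8 adds at C8a and the aryl anion closes on the ester, giving A7, which is identical with 16.
- Merits: the stereocentre comes from asymmetric reduction of a simple keto ester and is never touched again. The C5 methoxyl next to the aryne directs the oxygen to C8a. The union is late and convergent.
- Weak points: A9 needs ortho-halogenation, silylation and triflation of an electron-rich phenol, and the organometallic steps are not compatible with the flavone carbonyl. This forces the flavone construction to tolerate a triflate and a silyl group. The alkoxide of A8 can undergo retro-aldol cleavage or lose water to the cinnamate. The hydroxy ester is also a proton source for the aryl anion, which would give O-arylation without ring closure.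
- Comparison: the end game is the same (16 to 17), and the origin of the stereocentre is better here than in the chosen plan. The chosen plan sets against it a conjugate arylation of a class known for chromones and a ring A that needs no aryne precursor.

Key step: step 6

## Route

Assumption: the (S) enantiomer of the tert-butyl pyridine-oxazoline ligand is taken to give (2R)-2-arylchroman-4-ones, as it gives (R) adducts with cyclic enones; the (R) ligand is therefore specified, and its antipode would be used if the sense proved opposite.

Step 1
Reactants: 1 2,6-dimethoxy-1,4-benzoquinone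
Product: 2 2,6-dimethoxybenzene-1,4-diol
Conditions: H2 (1 atm), Pd/C, THF, rt; filtered and used at once under argon
Reagents that add atoms: none
Why: Catalytic hydrogenation reduces quinones to hydroquinones under mild conditions (quinone reduction); the air-sensitive product is not stored.

Step 2
Reactants: 2 2,6-dimethoxybenzene-1,4-diol
Product: 3 1-(3,6-dihydroxy-2,4-dimethoxyphenyl)ethan-1-one
Conditions: AcOH, BF3·OEt2, 90 °C; then H2O
Reagents that add atoms: acetic acid, CC(=O)O
Why: Friedel–Crafts C-acetylation of a polyoxygenated phenol (Fries-type, through the aryl acetate); the two free ring positions are equivalent and ortho to the unhindered hydroxyl, so a single ketone should result after hydrolysis of the boron complexes.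

Step 3
Reactants: 3 1-(3,6-dihydroxy-2,4-dimethoxyphenyl)ethan-1-one; 4 4-fluorobenzaldehyde
Product: 5 4-(3-acetyl-4-hydroxy-2,6-dimethoxyphenoxy)benzaldehyde
Conditions: K2CO3 (1.2 equiv), DMF, 100 °C, argon
Reagents that add atoms: none
Why: Nucleophilic aromatic substitution (addition–elimination) on the aldehyde-activated aryl fluoride; the hydroxyl next to the acetyl group is hydrogen-bonded and gives only a weakly nucleophilic, conjugated phenoxide, so the phenoxide between the methoxyl groups is arylated, in line with the known selective O-alkylation of this ketone. Air is excluded because 3 is a hydroquinone.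

Step 4
Reactants: 5 4-(3-acetyl-4-hydroxy-2,6-dimethoxyphenoxy)benzaldehyde
Product: 6 1-[3-(4-ethynylphenoxy)-6-hydroxy-2,4-dimethoxyphenyl]ethan-1-one
Conditions: (MeO)2P(O)C(N2)COMe, K2CO3, MeOH, 0 °C to rt
Reagents that add atoms: dimethyl (1-diazo-2-oxopropyl)phosphonate, COP(=O)(OC)C(=[N+]=[N-])C(C)=O
Why: Ohira–Bestmann (Seyferth–Gilbert) homologation; the diazophosphonate anion freed by methanolysis adds to the aldehyde, and loss of phosphate and N2 gives the terminal alkyne. The hindered aryl methyl ketone, present as its phenoxide, should not react.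

Step 5
Reactants: 7 3,5-bis(benzyloxy)phenol
Product: 8 3,5-bis(benzyloxy)-2-iodophenol
Conditions: NIS, CH2Cl2, −20 to 0 °C, dark
Reagents that add atoms: N-iodosuccinimide, O=C1CCC(=O)N1I
Why: Electrophilic aromatic iodination of an activated phenol; the two positions ortho to hydroxyl are equivalent and less hindered than the position between the benzyloxy groups, so the 2-iodide should predominate and is separated from the 4-iodide by chromatography.

Step 6
Reactants: 8 3,5-bis(benzyloxy)-2-iodophenol; 9 carbon monoxide; 6 1-[3-(4-ethynylphenoxy)-6-hydroxy-2,4-dimethoxyphenyl]ethan-1-one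
Product: 12 2-[4-(3-acetyl-4-hydroxy-2,6-dimethoxyphenoxy)phenyl]-5,7-bis(benzyloxy)-4H-chromen-4-one, via ortho-hydroxyaryl alkynone 10 (not isolated), via diethylamino enaminone 11 (not isolated)
Conditions: CO (20 atm), PdCl2(PPh3)2 (5 mol %), Et2NH, 120 °C, autoclave
Reagents that add atoms: none
Why: PdCl2(PPh3)2 (divalent palladium) is reduced in situ to zerovalent palladium, which inserts into the C–I bond of 8; CO insertion gives the aroylpalladium iodide, and coupling with the acetylide of 6 (Et2NH as base) gives alkynone 10, forming C4a–C4 and C4–C3. Et2NH then adds to the β-carbon of 10 to give enaminone 11, and the ortho phenol displaces the amine by 6-endo-trig addition–elimination, forming O1–C2 and closing ring E. The closest known reaction type is the palladium-catalysed carbonylative annulation of 2-iodophenols with terminal arylacetylenes in a secondary amine, which gives flavones. No stereocentre is formed. Three selectivities are needed: CO insertion before alkyne coupling (otherwise a 2-arylbenzofuran results), alkyne and not amine capture of the acylpalladium, and six- and not five-membered closure (aurone). The electron-rich aryl group of 8 migrates to CO readily and the CO pressure keeps the acyl complex populated, while the path through 11 puts the leaving group on C2 so that only 6-endo closure is productive. The chelated hydroxyl and the hindered acetyl group of 6 are spectators, being a poor nucleophile and a ketone that does not condense with Et2NH. The benzyl ethers tolerate amine and heat.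

Step 7
Reactants: 12 2-[4-(3-acetyl-4-hydroxy-2,6-dimethoxyphenoxy)phenyl]-5,7-bis(benzyloxy)-4H-chromen-4-one
Product: 14 6-{4-[5,7-bis(benzyloxy)-4-oxo-4H-chromen-2-yl]phenoxy}-5,7-dimethoxy-4H-chromen-4-one, via dimethylamino enaminone 13 (not isolated)
Conditions: Me2NCH(OMe)2, toluene, 100 °C; then 2 M HCl, CH2Cl2, rt
Reagents that add atoms: N,N-dimethylformamide dimethyl acetal, COC(OC)N(C)C
Why: Enaminone route to chromones; condensation of the methyl ketone with the formamide acetal gives 13, and acid promotes 6-endo-trig addition of the chelated phenol and loss of dimethylamine. The flavone and the benzyl ethers should be inert to both stages.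

Step 8
Reactants: 14 6-{4-[5,7-bis(benzyloxy)-4-oxo-4H-chromen-2-yl]phenoxy}-5,7-dimethoxy-4H-chromen-4-one; 15 4-(benzyloxy)phenylboronic acid
Product: 16 (2S)-2-[4-(benzyloxy)phenyl]-6-{4-[5,7-bis(benzyloxy)-4-oxo-4H-chromen-2-yl]phenoxy}-5,7-dimethoxy-2,3-dihydro-4H-chromen-4-one
Conditions: Pd(OCOCF3)2 (10 mol %), (R)-t-BuPyOx (12 mol %), NH4PF6, H2O, ClCH2CH2Cl, 60 °C
Reagents that add atoms: none
Why: Palladium-catalysed asymmetric conjugate addition of an arylboronic acid to a chromone; transmetalation gives a cationic arylpalladium complex (divalent palladium) of the pyridine-oxazoline ligand, which inserts C2=C3 with the aryl group delivered to the Re face of C2, and water protonates the palladium enolate, setting C2 as S. The 2-aryl enone of ring E is far less reactive, and the absence of base keeps ring C closed.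

Step 9
Reactants: 16 (2S)-2-[4-(benzyloxy)phenyl]-6-{4-[5,7-bis(benzyloxy)-4-oxo-4H-chromen-2-yl]phenoxy}-5,7-dimethoxy-2,3-dihydro-4H-chromen-4-one
Product: 17 (2S)-6-[4-(5,7-dihydroxy-4-oxo-4H-chromen-2-yl)phenoxy]-5-hydroxy-2-(4-hydroxyphenyl)-7-methoxy-2,3-dihydro-4H-chromen-4-one
Conditions: BCl3, C6HMe5, CH2Cl2, −78 to 0 °C; then MeOH
Reagents that add atoms: none
Why: Lewis-acid ether cleavage; BCl3 removes the three benzyl groups at low temperature with pentamethylbenzene trapping the benzyl cations, and on warming cleaves only the C5 methyl ether, which is activated by chelation of boron between O5 and the C4 carbonyl. The C7 methyl ether and the diaryl ether should survive, and no base is present to open ring C.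

## Compound list

1 | 2,6-dimethoxy-1,4-benzoquinone | COC1=CC(=O)C=C(OC)C1=O | starting material
2 | 2,6-dimethoxybenzene-1,4-diol | COc1cc(O)cc(OC)c1O | intermediate
3 | 1-(3,6-dihydroxy-2,4-dimethoxyphenyl)ethan-1-one | CC(=O)c1c(OC)c(O)c(OC)cc1O | intermediate
4 | 4-fluorobenzaldehyde | O=Cc1ccc(F)cc1 | starting material
5 | 4-(3-acetyl-4-hydroxy-2,6-dimethoxyphenoxy)benzaldehyde | CC(=O)c1c(O)cc(OC)c(Oc2ccc(C=O)cc2)c1OC | intermediate
6 | 1-[3-(4-ethynylphenoxy)-6-hydroxy-2,4-dimethoxyphenyl]ethan-1-one | CC(=O)c1c(O)cc(OC)c(Oc2ccc(C#C)cc2)c1OC | intermediate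
7 | 3,5-bis(benzyloxy)phenol | Oc1cc(OCc2ccccc2)cc(OCc2ccccc2)c1 | starting material
8 | 3,5-bis(benzyloxy)-2-iodophenol | Oc1cc(OCc2ccccc2)cc(OCc2ccccc2)c1I | intermediate
9 | carbon monoxide | [C-]#[O+] | starting material
10 | 3-[4-(3-acetyl-4-hydroxy-2,6-dimethoxyphenoxy)phenyl]-1-[2,4-bis(benzyloxy)-6-hydroxyphenyl]prop-2-yn-1-one (formed and consumed in step 6) | CC(=O)c1c(O)cc(OC)c(Oc2ccc(cc2)C#CC(=O)c2c(O)cc(OCc3ccccc3)cc2OCc2ccccc2)c1OC | intermediate
11 | 3-[4-(3-acetyl-4-hydroxy-2,6-dimethoxyphenoxy)phenyl]-1-[2,4-bis(benzyloxy)-6-hydroxyphenyl]-3-(diethylamino)prop-2-en-1-one, alkene geometry not defined (formed and consumed in step 6) | CCN(CC)C(=CC(=O)c1c(O)cc(OCc2ccccc2)cc1OCc1ccccc1)c1ccc(Oc2c(OC)cc(O)c(C(C)=O)c2OC)cc1 | intermediate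
12 | 2-[4-(3-acetyl-4-hydroxy-2,6-dimethoxyphenoxy)phenyl]-5,7-bis(benzyloxy)-4H-chromen-4-one | CC(=O)c1c(O)cc(OC)c(Oc2ccc(cc2)-c2cc(=O)c3c(OCc4ccccc4)cc(OCc4ccccc4)cc3o2)c1OC | intermediate
13 | (E)-1-{3-[4-(5,7-bis(benzyloxy)-4-oxo-4H-chromen-2-yl)phenoxy]-6-hydroxy-2,4-dimethoxyphenyl}-3-(dimethylamino)prop-2-en-1-one (formed and consumed in step 7) | CN(C)/C=C/C(=O)c1c(O)cc(OC)c(Oc2ccc(cc2)-c2cc(=O)c3c(OCc4ccccc4)cc(OCc4ccccc4)cc3o2)c1OC | intermediate
14 | 6-{4-[5,7-bis(benzyloxy)-4-oxo-4H-chromen-2-yl]phenoxy}-5,7-dimethoxy-4H-chromen-4-one | COc1cc2occc(=O)c2c(OC)c1Oc1ccc(cc1)-c1cc(=O)c2c(OCc3ccccc3)cc(OCc3ccccc3)cc2o1 | intermediate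
15 | 4-(benzyloxy)phenylboronic acid | OB(O)c1ccc(OCc2ccccc2)cc1 | starting material
16 | (2S)-2-[4-(benzyloxy)phenyl]-6-{4-[5,7-bis(benzyloxy)-4-oxo-4H-chromen-2-yl]phenoxy}-5,7-dimethoxy-2,3-dihydro-4H-chromen-4-one | COc1cc2c(c(OC)c1Oc1ccc(-c3cc(=O)c4c(OCc5ccccc5)cc(OCc5ccccc5)cc4o3)cc1)C(=O)C[C@@H](c1ccc(OCc3ccccc3)cc1)O2 | intermediate
17 | (2S)-6-[4-(5,7-dihydroxy-4-oxo-4H-chromen-2-yl)phenoxy]-5-hydroxy-2-(4-hydroxyphenyl)-7-methoxy-2,3-dihydro-4H-chromen-4-one | COc1cc2c(c(O)c1Oc1ccc(-c3cc(=O)c4c(O)cc(O)cc4o3)cc1)C(=O)C[C@@H](c1ccc(O)cc1)O2 | target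

## Summary and risks

Total step count: 9. Longest linear sequence: 8 steps (1, 2, 3, 4, 6, 7, 8, 9); step 5 is the one-step side branch.

**Step 6 (key step).** The most likely failure is slow oxidative addition at the doubly ortho-substituted, electron-rich C–I bond. Amine capture of the acylpalladium (giving the diethylamide), reductive loss of iodine, or direct coupling without CO followed by 5-endo closure could then outrun the wanted sequence. The fallback separates the palladium chemistry from the ring closure and removes both the free phenol and the secondary amine from the coupling. It sets out from 8, which is acetylated (Ac2O, pyridine) to 3,5-bis(benzyloxy)-2-iodophenyl acetate F1. F1 is coupled with 6 and CO (1 atm) using PdCl2(PPh3)2 and Et3N in THF, giving 3,5-bis(benzyloxy)-2-{3-[4-(3-acetyl-4-hydroxy-2,6-dimethoxyphenoxy)phenyl]prop-2-ynoyl}phenyl acetate F2, which is isolated. Treatment of F2 with Et2NH in ethanol at room temperature removes the acetyl group and closes ring E through the enaminone, returning to the route at 12.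

**Step 8.** The chromone is electron-rich and carries a peri methoxyl group, so slow insertion, protodeboronation of the electron-rich boronic acid, or insufficient facial selectivity are the likely failures. The fallback sets out from 12. Claisen–Schmidt condensation with 4-(benzyloxy)benzaldehyde (Ba(OH)2, MeOH/THF, rt) gives (E)-1-{3-[4-(5,7-bis(benzyloxy)-4-oxo-4H-chromen-2-yl)phenoxy]-6-hydroxy-2,4-dimethoxyphenyl}-3-[4-(benzyloxy)phenyl]prop-2-en-1-one F3. Cyclisation with NaOAc in refluxing ethanol gives racemic 2-[4-(benzyloxy)phenyl]-6-{4-[5,7-bis(benzyloxy)-4-oxo-4H-chromen-2-yl]phenoxy}-5,7-dimethoxy-2,3-dihydro-4H-chromen-4-one F4. Preparative chromatography on a chiral stationary phase separates 16 from its (2R)-enantiomer F5, returning to the route at 16; step 7 is then not needed.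

**Step 9.** The likely failure is loss of enantiopurity by Lewis-acid-assisted opening of ring C at the benzylic C2–O1 bond, which the para oxygen of ring B assists. Incomplete cleavage of the C5 methyl ether and C-benzylation of the phloroglucinol ring are further risks. The fallback moves the ether cleavage in front of the stereocentre. It sets out from 14, which is treated with BCl3 and pentamethylbenzene to give 6-[4-(5,7-dihydroxy-4-oxo-4H-chromen-2-yl)phenoxy]-5-hydroxy-7-methoxy-4H-chromen-4-one F6. F6 is then arylated with (4-hydroxyphenyl)boronic acid under the conditions of step 8, which tolerate free phenols, and the route is rejoined at 17.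

**Step 3.** The hindered phenoxide needs heat, and at that temperature condensation between the methyl ketone and the aldehyde, arylation at the chelated oxygen, or oxidation of the hydroquinone may intervene. The fallback avoids both heat and the aldehyde. It sets out from 3, which is arylated at room temperature with bis(4-bromophenyl)iodonium triflate and K2CO3 in MeCN to 1-[3-(4-bromophenoxy)-6-hydroxy-2,4-dimethoxyphenyl]ethan-1-one F7. Sonogashira coupling with trimethylsilylacetylene (PdCl2(PPh3)2, CuI, Et3N, 70 °C) gives 1-{6-hydroxy-2,4-dimethoxy-3-[4-(trimethylsilylethynyl)phenoxy]phenyl}ethan-1-one F8. K2CO3 in MeOH removes the silyl group, returning to the route at 6 and bypassing 5.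

**Step 5.** Iodination may go para to hydroxyl, between the benzyloxy groups, or twice. The fallback fixes the site by directed metalation. It sets out from 7, which is converted (MOMCl, i-Pr2NEt) to 1,3-bis(benzyloxy)-5-(methoxymethoxy)benzene F9. Lithiation with n-BuLi in THF at the carbon between the acetal oxygen and a benzyloxy group, then I2, gives 1,5-bis(benzyloxy)-2-iodo-3-(methoxymethoxy)benzene F10. HCl in MeOH removes the acetal, returning to the route at 8.

## Further compounds

F1 | step 6 | 3,5-bis(benzyloxy)-2-iodophenyl acetate | CC(=O)Oc1cc(OCc2ccccc2)cc(OCc2ccccc2)c1I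
F2 | step 6 | 3,5-bis(benzyloxy)-2-{3-[4-(3-acetyl-4-hydroxy-2,6-dimethoxyphenoxy)phenyl]prop-2-ynoyl}phenyl acetate | CC(=O)Oc1cc(OCc2ccccc2)cc(OCc2ccccc2)c1C(=O)C#Cc1ccc(Oc2c(OC)cc(O)c(C(C)=O)c2OC)cc1
F3 | step 8 | (E)-1-{3-[4-(5,7-bis(benzyloxy)-4-oxo-4H-chromen-2-yl)phenoxy]-6-hydroxy-2,4-dimethoxyphenyl}-3-[4-(benzyloxy)phenyl]prop-2-en-1-one | O=C(/C=C/c1ccc(OCc2ccccc2)cc1)c1c(O)cc(OC)c(Oc2ccc(cc2)-c2cc(=O)c3c(OCc4ccccc4)cc(OCc4ccccc4)cc3o2)c1OC
F4 | step 8 | racemic 2-[4-(benzyloxy)phenyl]-6-{4-[5,7-bis(benzyloxy)-4-oxo-4H-chromen-2-yl]phenoxy}-5,7-dimethoxy-2,3-dihydro-4H-chromen-4-one | COc1cc2c(c(OC)c1Oc1ccc(-c3cc(=O)c4c(OCc5ccccc5)cc(OCc5ccccc5)cc4o3)cc1)C(=O)CC(c1ccc(OCc3ccccc3)cc1)O2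
F5 | step 8 | (2R)-2-[4-(benzyloxy)phenyl]-6-{4-[5,7-bis(benzyloxy)-4-oxo-4H-chromen-2-yl]phenoxy}-5,7-dimethoxy-2,3-dihydro-4H-chromen-4-one | COc1cc2c(c(OC)c1Oc1ccc(-c3cc(=O)c4c(OCc5ccccc5)cc(OCc5ccccc5)cc4o3)cc1)C(=O)C[C@H](c1ccc(OCc3ccccc3)cc1)O2
F6 | step 9 | 6-[4-(5,7-dihydroxy-4-oxo-4H-chromen-2-yl)phenoxy]-5-hydroxy-7-methoxy-4H-chromen-4-one | COc1cc2occc(=O)c2c(O)c1Oc1ccc(cc1)-c1cc(=O)c2c(O)cc(O)cc2o1
F7 | step 3 | 1-[3-(4-bromophenoxy)-6-hydroxy-2,4-dimethoxyphenyl]ethan-1-one | CC(=O)c1c(O)cc(OC)c(Oc2ccc(Br)cc2)c1OC
F8 | step 3 | 1-{6-hydroxy-2,4-dimethoxy-3-[4-(trimethylsilylethynyl)phenoxy]phenyl}ethan-1-one | CC(=O)c1c(O)cc(OC)c(Oc2ccc(C#C[Si](C)(C)C)cc2)c1OC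
F9 | step 5 | 1,3-bis(benzyloxy)-5-(methoxymethoxy)benzene | COCOc1cc(OCc2ccccc2)cc(OCc2ccccc2)c1
F10 | step 5 | 1,5-bis(benzyloxy)-2-iodo-3-(methoxymethoxy)benzene | COCOc1cc(OCc2ccccc2)cc(OCc2ccccc2)c1I
A1 | alternative 1 | methyl 4-[2,6-dimethoxy-4-(triisopropylsilyloxy)phenoxy]benzoate | COC(=O)c1ccc(Oc2c(OC)cc(O[Si](C(C)C)(C(C)C)C(C)C)cc2OC)cc1
A2 | alternative 1 | 2-(ethynyloxy)-1,3-dimethoxy-5-(triisopropylsilyloxy)benzene | C#COc1c(OC)cc(O[Si](C(C)C)(C(C)C)C(C)C)cc1OC
A3 | alternative 1 | methyl coumalate (methyl 2-oxo-2H-pyran-5-carboxylate) | COC(=O)C1=COC(=O)C=C1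
A4 | alternative 2 | (2S)-2-[4-(benzyloxy)phenyl]-6-{4-[5,7-bis(benzyloxy)-4-oxo-4H-chromen-2-yl]phenoxy}-5-hydroxy-7-methoxy-2,3-dihydro-4H-chromen-4-one | COc1cc2c(c(O)c1Oc1ccc(-c3cc(=O)c4c(OCc5ccccc5)cc(OCc5ccccc5)cc4o3)cc1)C(=O)C[C@@H](c1ccc(OCc3ccccc3)cc1)O2
A5 | alternative 2 | (2S)-2-[4-(benzyloxy)phenyl]-5-bromo-2,3-dihydro-4H-pyran-4-one | O=C1C[C@@H](c2ccc(OCc3ccccc3)cc2)OC=C1Br
A6 | alternative 2 | 5,7-bis(benzyloxy)-2-(4-{[1,3-dimethoxy-1-(trimethylsilyloxy)buta-1,3-dien-2-yl]oxy}phenyl)-4H-chromen-4-one | C=C(OC)C(Oc1ccc(cc1)-c1cc(=O)c2c(OCc3ccccc3)cc(OCc3ccccc3)cc2o1)=C(OC)O[Si](C)(C)C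
A7 | alternative 3 | (2S)-2-[4-(benzyloxy)phenyl]-6-{4-[5,7-bis(benzyloxy)-4-oxo-4H-chromen-2-yl]phenoxy}-5,7-dimethoxy-2,3-dihydro-4H-chromen-4-one (identical with 16) | COc1cc2c(c(OC)c1Oc1ccc(-c3cc(=O)c4c(OCc5ccccc5)cc(OCc5ccccc5)cc4o3)cc1)C(=O)C[C@@H](c1ccc(OCc3ccccc3)cc1)O2
A8 | alternative 3 | ethyl (3S)-3-[4-(benzyloxy)phenyl]-3-hydroxypropanoate | CCOC(=O)C[C@@H](c1ccc(OCc2ccccc2)cc1)O
A9 | alternative 3 | 4-{4-[5,7-bis(benzyloxy)-4-oxo-4H-chromen-2-yl]phenoxy}-3,5-dimethoxy-2-(trimethylsilyl)phenyl trifluoromethanesulfonate | COc1cc(OS(=O)(=O)C(F)(F)F)c([Si](C)(C)C)c(OC)c1Oc1ccc(cc1)-c1cc(=O)c2c(OCc3ccccc3)cc(OCc3ccccc3)cc2o1
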